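**Plan**
1. Cuts: the ring B quinone goes back to a para-methoxyphenol masked as its benzyl ether. C2 is raised to a methyl acetal. Ring C is then opened at C3–C4 and O1–C2 in one retro-[4+2].
2. Enabling feature: ring C (O1, C2, C3, C4, C4a, C8a) shares C4a–C8a with the electron-rich ring A. C4=C4a–C8a=O1 is therefore an o-quinone methide, stabilised by O1 and by the 7-OMe para to C4a, and C2=C3 is an enol ether carrying ring B on C3.
3. Forward order: rings A and B are bought as arenes. Ring A becomes a salicyl alcohol (one step) and ring B an (E)-β-aryl enol ether (three steps). Ring C is the only ring built, and it closes when the two halves are joined.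
4. Endgame: C2 is deoxygenated, the benzyl ether is removed, and ring B is oxidised to the quinone.
5. Stereochemistry: the single stereocentre C3 (S) comes from enantioface selection at the enol ether β-carbon by a chiral phosphoric acid bound to the methide. The C2 acetal centre is transient.

Key step: step 5

Numbering follows the isoflavan convention (O1, C2, C3, C4, C4a to C8a; primed locants for ring B).
Assumption: for a methide without a substituent on C4, the sense of induction of the chiral acid cannot be read off a close analogue. The (R)-acid is written, and its equally available mirror image is used if the first run shows the opposite sense.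

Step 1
Reactants: 1 2-hydroxy-4,5-dimethoxybenzaldehyde
Product: 2 2-(hydroxymethyl)-4,5-dimethoxyphenol
Conditions: NaBH4, MeOH/THF, 0 °C; sat. aq. NH4Cl work-up
Reagents that add atoms: none
Why: Borohydride reduction of an aryl aldehyde; the near-neutral work-up and prompt use keep the electron-rich, acid-sensitive salicyl alcohol from ionising too early.

Step 2
Reactants: 3 2,3,4-trimethoxyphenol
Product: 5 2-hydroxy-3,4,5-trimethoxybenzaldehyde, via hydroxymethylphenol 4 (not isolated)
Conditions: MgCl2, Et3N, (CH2O)n, MeCN, reflux; then 1 M HCl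
Reagents that add atoms: paraformaldehyde (reacts as formaldehyde), C=O
Why: Magnesium-mediated ortho-formylation of a phenol (Casnati–Skattebøl reaction): the magnesium phenoxide delivers formaldehyde only to the one free ortho carbon, and a second formaldehyde accepts hydride from magnesium-bound 4 in an Oppenauer-type transfer.

Step 3
Reactants: 5 2-hydroxy-3,4,5-trimethoxybenzaldehyde
Product: 6 2-(benzyloxy)-3,4,5-trimethoxybenzaldehyde
Conditions: BnBr, K2CO3, DMF, rt
Reagents that add atoms: benzyl bromide, BrCc1ccccc1
Why: Williamson ether synthesis on the acidic, chelated phenol; the benzyl group keeps the 2'-oxygen distinct from the methyl ethers so that only ring B can be oxidised at the end.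

Step 4
Reactants: 6 2-(benzyloxy)-3,4,5-trimethoxybenzaldehyde; 7 (methoxymethyl)triphenylphosphonium chloride
Product: 9 2-(benzyloxy)-3,4,5-trimethoxy-1-[(E)-2-methoxyethenyl]benzene, via phosphorus ylide 8 (not isolated)
Conditions: KOtBu, THF, 0 °C to rt; chromatography on Et3N-washed silica gel to collect the E isomer
Reagents that add atoms: none
Why: Wittig methoxymethylenation of an aryl aldehyde; the non-stabilised alkoxy ylide gives both alkene geometries, so the E isomer is secured by separation on base-washed silica gel, which also prevents hydrolysis.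

Step 5
Reactants: 2 2-(hydroxymethyl)-4,5-dimethoxyphenol; 9 2-(benzyloxy)-3,4,5-trimethoxy-1-[(E)-2-methoxyethenyl]benzene
Product: 11 (2R,3S)-3-[2-(benzyloxy)-3,4,5-trimethoxyphenyl]-2,6,7-trimethoxy-3,4-dihydro-2H-chromene (trans acetal), via o-quinone methide 10 (not isolated)
Conditions: (R)-3,3'-bis(2,4,6-triisopropylphenyl)-1,1'-binaphthyl-2,2'-diyl hydrogen phosphate (10 mol %), 5 Å MS, toluene/CH2Cl2, −20 to 0 °C, slow addition of 2 (1.3 equiv)
Reagents that add atoms: none
Why: The phosphoric acid protonates the benzylic hydroxyl group of 2, and electron push from the phenolic oxygen and the para methoxy group expels water to give methide 10, which stays hydrogen-bonded to the chiral phosphate through its carbonyl oxygen. The nucleophilic β-carbon of 9 (future C3) bonds to the methide CH2 (C4) while O1 closes on the developing oxocarbenium carbon C2, so ring C forms as the six-membered adduct of an asynchronous inverse-electron-demand hetero-Diels–Alder reaction (6-exo-trig capture of the oxocarbenium ion in the stepwise limit). The closest known reaction types are the chiral phosphoric acid catalysed [4+2] cycloadditions of in situ generated o-quinone methides with enamides, vinyl sulfides and styrenes, and the racemic cycloaddition of CH2-terminated o-quinone methides with β-aryl enol ethers. C3 is controlled by the catalyst pocket, which leaves one face of the bound heterodiene open and so decides which enantioface of the β-carbon meets C4. C2 follows from suprafacial addition to the E alkene (methoxy trans to aryl, with no endo/exo issue because C4 is a CH2 group) and is erased in step 6. Regiochemistry is fixed by the matched polarity of enol ether and methide, and chemoselectivity over methide oligomerisation and enol ether hydrolysis is served by the slow addition of 2, the molecular sieves and the low temperature.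

Step 6
Reactants: 11 (2R,3S)-3-[2-(benzyloxy)-3,4,5-trimethoxyphenyl]-2,6,7-trimethoxy-3,4-dihydro-2H-chromene
Product: 12 (3S)-3-[2-(benzyloxy)-3,4,5-trimethoxyphenyl]-6,7-dimethoxy-3,4-dihydro-2H-chromene
Conditions: Et3SiH, BF3·OEt2, CH2Cl2, −78 to −40 °C
Reagents that add atoms: none
Why: Ionic hydrogenation of a cyclic acetal (Lewis acid/silane reduction): BF3 ionises the exocyclic C2–OMe bond and the ring oxocarbenium ion takes hydride from Et3SiH at low temperature before it can lose the C3 proton, so the C2 centre vanishes, C3 stays S, and the benzyl and methyl aryl ethers are inert.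

Step 7
Reactants: 12 (3S)-3-[2-(benzyloxy)-3,4,5-trimethoxyphenyl]-6,7-dimethoxy-3,4-dihydro-2H-chromene
Product: 13 6-[(3S)-6,7-dimethoxy-3,4-dihydro-2H-chromen-3-yl]-2,3,4-trimethoxyphenol
Conditions: H2 (1 atm), 10% Pd/C, EtOAc/EtOH, rt
Reagents that add atoms: none
Why: Heterogeneous hydrogenolysis of a benzyl aryl ether; the aryl methyl ethers, the non-benzylic O1–C2 bond and the C3 centre are untouched under one atmosphere of hydrogen.

Step 8
Reactants: 13 6-[(3S)-6,7-dimethoxy-3,4-dihydro-2H-chromen-3-yl]-2,3,4-trimethoxyphenol
Product: 15 target, via dienone hemiketal 14 (not isolated)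
Conditions: PhI(OAc)2, MeCN/H2O (4:1), 0 °C
Reagents that add atoms: water, O
Why: Oxidative demethylation of a para-methoxyphenol with a trivalent iodine reagent: the phenol binds to iodine, water adds at C5' para to it, and hemiketal 14 loses methanol to give the 1,4-quinone, while ring A has no free hydroxyl group and is left alone, and the near-neutral medium spares the C3–H next to the quinone.

**Compound list**
1 | 2-hydroxy-4,5-dimethoxybenzaldehyde | COc1cc(O)c(C=O)cc1OC | starting material
2 | 2-(hydroxymethyl)-4,5-dimethoxyphenol | COc1cc(O)c(CO)cc1OC | intermediate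
3 | 2,3,4-trimethoxyphenol | COc1ccc(O)c(OC)c1OC | starting material
4 | 6-(hydroxymethyl)-2,3,4-trimethoxyphenol (magnesium-bound, not isolated) | COc1cc(CO)c(O)c(OC)c1OC | intermediate
5 | 2-hydroxy-3,4,5-trimethoxybenzaldehyde | COc1cc(C=O)c(O)c(OC)c1OC | intermediate
6 | 2-(benzyloxy)-3,4,5-trimethoxybenzaldehyde | COc1cc(C=O)c(OCc2ccccc2)c(OC)c1OC | intermediate
7 | (methoxymethyl)triphenylphosphonium chloride | COC[P+](c1ccccc1)(c1ccccc1)c1ccccc1.[Cl-] | starting material
8 | (methoxymethylidene)triphenylphosphorane (not isolated) | COC=P(c1ccccc1)(c1ccccc1)c1ccccc1 | intermediate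
9 | 2-(benzyloxy)-3,4,5-trimethoxy-1-[(E)-2-methoxyethenyl]benzene | CO/C=C/c1cc(OC)c(OC)c(OC)c1OCc1ccccc1 | intermediate
10 | 3,4-dimethoxy-6-methylidenecyclohexa-2,4-dien-1-one (o-quinone methide, not isolated) | C=C1C=C(OC)C(OC)=CC1=O | intermediate
11 | (2R,3S)-3-[2-(benzyloxy)-3,4,5-trimethoxyphenyl]-2,6,7-trimethoxy-3,4-dihydro-2H-chromene | COc1cc([C@H]2[C@H](OC)Oc3cc(OC)c(OC)cc3C2)c(OCc2ccccc2)c(OC)c1OC | intermediate
12 | (3S)-3-[2-(benzyloxy)-3,4,5-trimethoxyphenyl]-6,7-dimethoxy-3,4-dihydro-2H-chromene | COc1cc([C@H]2COc3cc(OC)c(OC)cc3C2)c(OCc2ccccc2)c(OC)c1OC | intermediate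
13 | 6-[(3S)-6,7-dimethoxy-3,4-dihydro-2H-chromen-3-yl]-2,3,4-trimethoxyphenol | COc1cc([C@H]2COc3cc(OC)c(OC)cc3C2)c(O)c(OC)c1OC | intermediate
14 | 6-[(3S)-6,7-dimethoxy-3,4-dihydro-2H-chromen-3-yl]-4-hydroxy-2,3,4-trimethoxycyclohexa-2,5-dien-1-one (hemiketal carbon unassigned, not isolated) | COC1=C(OC)C(O)(OC)C=C([C@H]2COc3cc(OC)c(OC)cc3C2)C1=O | intermediate
15 | 5-[(3S)-6,7-dimethoxy-3,4-dihydro-2H-chromen-3-yl]-2,3-dimethoxycyclohexa-2,5-diene-1,4-dione | COC1=C(OC)C(=O)C([C@H]2COc3cc(OC)c(OC)cc3C2)=CC1=O | target

Total step count: 8. Longest linear sequence: 7 (steps 2 to 8, from 2,3,4-trimethoxyphenol).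

**Steps most likely to fail**

Step 5. What may go wrong:
- Poor enantioface selection at the β-carbon, because the enol ether has no hydrogen-bond donor to anchor it to the phosphate and the methide carbon carries no substituent.
- Oligomerisation of the methide.
- Acid-induced hydrolysis or isomerisation of the enol ether.

The fallback replaces the cycloaddition by an auxiliary-controlled alkylation and closes ring C at O1–C8a. It sets out from 9 (either alkene geometry serves) and comes back at 12. Aqueous HCl in THF hydrolyses 9 to the arylacetaldehyde F1. Pinnick oxidation (NaClO2, NaH2PO4, 2-methylbut-2-ene, tBuOH/H2O) gives the arylacetic acid F2. Its mixed pivalic anhydride (pivaloyl chloride, Et3N) acylates lithiated (S)-4-benzyl-1,3-oxazolidin-2-one to give the N-arylacetyl oxazolidinone F3. Evans alkylation of the chelated sodium Z-enolate (NaN(SiMe3)2, THF, −78 °C) uses commercial 2-bromo-4,5-dimethoxybenzyl bromide. Attack on the face away from the auxiliary benzyl group should give the (2S)-alkylated imide F4. LiBH4 (THF/MeOH, 0 °C) releases the auxiliary and gives the (2S)-primary alcohol F5. Intramolecular Buchwald–Hartwig aryl etherification (Pd(OAc)2, 2-(di-tert-butylphosphino)-1,1'-binaphthyl, Cs2CO3, toluene, 80 °C) then closes ring C to 12. This pairing of alkylation and etherification is an established entry to enantiopure isoflavans.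

Step 6. What may go wrong:
- Loss of configurational integrity at C3 through reversible proton loss from the oxocarbenium ion.
- Competing endocyclic C–O cleavage.
- Participation of the neighbouring benzyloxy oxygen.

The fallback opens the ring on purpose and recloses it at a primary carbon. It sets out from 11 and comes back at 12. Mild hydrolysis (AcOH/H2O/THF, rt) gives the lactol F6. Immediate NaBH4 reduction (EtOH, 0 °C) traps the open α-aryl aldehyde form faster than it enolises and gives the phenol alcohol F7. Mitsunobu cyclisation (PPh3, DIAD, THF, 0 °C) forms O1–C2 by substitution at the primary carbon without touching C3. Ring A carries the only free phenol, so only the six-membered ring can form.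

Step 4. What may go wrong: poor geometric selectivity of the Wittig reaction, and isomerisation or hydrolysis during the separation. The fallback builds the E alkene stereoselectively and puts the oxygen on afterwards. It sets out from 6 and comes back at 9. Takai iodoolefination (CHI3, CrCl2, THF, 0 °C), which favours the E alkene with aryl aldehydes, gives the (E)-vinyl iodide F8. Copper-catalysed C–O coupling with methanol (CuI, 3,4,7,8-tetramethyl-1,10-phenanthroline, Cs2CO3, MeOH/toluene, 80 °C) proceeds with retention of alkene geometry and gives 9.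

**Further compounds**
F1 | step 5 | [2-(benzyloxy)-3,4,5-trimethoxyphenyl]acetaldehyde | O=CCc1cc(OC)c(OC)c(OC)c1OCc1ccccc1
F2 | step 5 | [2-(benzyloxy)-3,4,5-trimethoxyphenyl]acetic acid | OC(=O)Cc1cc(OC)c(OC)c(OC)c1OCc1ccccc1
F3 | step 5 | (4S)-4-benzyl-3-{[2-(benzyloxy)-3,4,5-trimethoxyphenyl]acetyl}-1,3-oxazolidin-2-one | O=C(Cc1cc(OC)c(OC)c(OC)c1OCc1ccccc1)N1[C@@H](Cc2ccccc2)COC1=O
F4 | step 5 | (4S)-4-benzyl-3-[(2S)-2-[2-(benzyloxy)-3,4,5-trimethoxyphenyl]-3-(2-bromo-4,5-dimethoxyphenyl)propanoyl]-1,3-oxazolidin-2-one | O=C([C@@H](Cc1cc(OC)c(OC)cc1Br)c1cc(OC)c(OC)c(OC)c1OCc1ccccc1)N1[C@@H](Cc2ccccc2)COC1=O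
F5 | step 5 | (2S)-2-[2-(benzyloxy)-3,4,5-trimethoxyphenyl]-3-(2-bromo-4,5-dimethoxyphenyl)propan-1-ol | OC[C@@H](Cc1cc(OC)c(OC)cc1Br)c1cc(OC)c(OC)c(OC)c1OCc1ccccc1
F6 | step 6 | (3S)-3-[2-(benzyloxy)-3,4,5-trimethoxyphenyl]-6,7-dimethoxy-3,4-dihydro-2H-chromen-2-ol (anomer mixture) | COc1cc([C@H]2C(O)Oc3cc(OC)c(OC)cc3C2)c(OCc2ccccc2)c(OC)c1OC
F7 | step 6 | 2-[(2S)-2-[2-(benzyloxy)-3,4,5-trimethoxyphenyl]-3-hydroxypropyl]-4,5-dimethoxyphenol | OC[C@@H](Cc1cc(OC)c(OC)cc1O)c1cc(OC)c(OC)c(OC)c1OCc1ccccc1
F8 | step 4 | 2-(benzyloxy)-1-[(E)-2-iodoethenyl]-3,4,5-trimethoxybenzene | I/C=C/c1cc(OC)c(OC)c(OC)c1OCc1ccccc1
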